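The north flask is the one asked about: you have followed it to 12.0 min and must carry it on to 30 min.

common to all: substrate 0.30 M; gas phase 21 mM (held); free catalyst 11 mM

| flask | added ligand | remark | time |
|---|---|---|---|
| north | 16 mM | the very flask that is asked about, followed so far |  |
| north-west | 24 mM | run made earlier |  |
| flask | 16 mM |  | 30 min |

- north (time / min: product / %, substrate / %): 1.00: 1.8, 99.7; 1.50: 1.7, 98.7; 2.50: 2.4, 97.2; 4.00: 4.7, 93.9; 8.00: 12.1, 90.3; 12.0: 16.4, 82.3
- north-west (time / min: product / %, substrate / %): 1.00: 0.2, 100.9; 1.50: 0, 100.4; 2.50: 0.6, 97.9; 4.00: 1.8, 98.4; 8.00: 6.4, 92.8; 12.0: 9.9, 91.2

(each reading ± 1 percentage point)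

- what was read earlier has a scatter of 1 percentage point, one standard deviation
- at the start none of the gas phase is in solution

* amount of product at 30 min, in percent of the substrate charged
* concentration of dissolved gas in solution at 30 min, in percent of saturation

At the start none of the gas phase is in solution, and the north run shows just 4.7% product at 4.00 min, so you leave the first minutes out of the reckoning. From there on you can read a pseudo-first-order constant, the share of the remaining substrate converted per minute, from the product readings of the north run at 4.00 min and 12.0 min: 0.0164 /min, a reading that carries their scatter. The north-west run reached less product at 12.0 min, 9.9% with 24 mM of added ligand, but the asked flask has the north charge, so you use the north constant. You then extrapolate just the stretch beyond the last reading, 18.0 min at that constant, and your own reckoning gives 37.7% product.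

The forecast is a little lower, 36% (27% to 45%), with dissolved gas at 85% of saturation (60% to 97%), and among its grounds is that "the reaction looks mainly kinetically limited rather than transfer limited".

The flask gives 37.3% product and 85.1% of saturation.

    free catalyst + added ligand ⇌ idle complex, settled at all times (K = 1600 /M)
    substrate + dissolved gas + free catalyst → free catalyst + product (k = 16.4 /M²/s)
    gas phase ⇌ dissolved gas, rate k3*(csat - [dissolved gas]) (kL = 0.0161 /s)
    free catalyst → spent catalyst (k = 3.98 × 10⁻⁴ /s)

The constant leaves 62.3% of the substrate in this flask at 30 min, and the flask holds 63%. Now take the same flask left until 50 min. Running the constant on from the last reading for 38.0 min gives 55.1% product, and that flask holds 54.0% product, with 46.0% of the substrate left.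

Readings and results are simulated for substances that don't exist.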